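**Retrosynthetic overview**
1. Target 21 ⇐ last-step allylic hydroxylation of the C15 methyl (SeO2) of 20 ⇐ C8 angelate, C9 acetate put stepwise on diol 17 ⇐ acetonide 16.
2. 16 ⇐ C6–C7 bond: electroreductive CrCl2-catalysed intramolecular allylation/lactonisation of bromo-enal 14; the ten-membered carbocycle and the trans-fused α-methylene-γ-lactone form together, and C6/C7 are set by C8/C9.
3. 14 ⇐ Morita–Baylis–Hillman reaction and SN2' bromination at C7 of dialdehyde 11 ⇐ diester 8.
4. 8 ⇐ C9–C10 bond: visible-light Ir/Ni decarboxylative alkenylation of L-tartrate monoacid 7 (source of C8 and C9) with (Z)-α-bromoenoate 5, made from neryl acetate, which supplies the ring-cis C4=C5 olefin.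
5. Ring order: dioxolane (bought) → carbocycle plus lactone in one step (step 9) → dioxolane removed.

Assumption: germacrane numbering is used for locants (lactone carbonyl C12, exocyclic methylene C13, ester carbon C14, C4 substituent C15); 1, 4, 6, 12 and 19 are taken as commercial. The descriptor at C7 is R in 17, 18, F1, F6 and F7 only because a free 8-OH changes the CIP ranking; the geometry is the same throughout.

**Step 1**
Reactants: 1 neryl acetate
Product: 3 (4Z)-6-acetoxy-4-methylhex-4-enal, via secondary ozonide 2 (not isolated)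
Conditions: O3 (1.0 equiv), CH2Cl2, −78 °C; then Me2S, −78 °C → rt
Reagents that add atoms: ozone, [O-][O+]=O
Why: Chemoselective ozonolysis (Criegee mechanism, reductive work-up) cleaves only the electron-rich 6,7-alkene because the 2,3-alkene is deactivated by the allylic acetate, so the Z geometry that becomes the ring-cis C4=C5 olefin is untouched.

**Step 2**
Reactants: 3 (4Z)-6-acetoxy-4-methylhex-4-enal; 4 methyl (triphenylphosphoranylidene)acetate
Product: 5 methyl (2Z,6Z)-8-acetoxy-2-bromo-6-methylocta-2,6-dienoate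
Conditions: 4, NBS, CH2Cl2, −20 °C, 30 min; then 3, −20 °C → rt, 12 h
Reagents that add atoms: N-bromosuccinimide, BrN1C(=O)CCC1=O
Why: Wittig olefination with the α-bromo stabilised ylide made in the flask gives the (Z)-2-bromoenoate (alkyl cis to Br, trans to CO2Me), the geometry later carried with retention into the ring-cis C1=C10 enoate.

**Step 3**
Reactants: 6 dimethyl (4R,5R)-2,2-dimethyl-1,3-dioxolane-4,5-dicarboxylate (dimethyl 2,3-O-isopropylidene-L-tartrate)
Product: 7 (4R,5R)-5-(methoxycarbonyl)-2,2-dimethyl-1,3-dioxolane-4-carboxylic acid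
Conditions: KOH (1.0 equiv), MeOH, 0 °C → rt; then 1 M HCl to pH 2
Reagents that add atoms: potassium hydroxide, [K+].[OH-]
Why: Mono-saponification of the C2-symmetric diester (both esters equivalent, the carboxylate slows the second hydrolysis) gives the monoacid without touching the two tartrate stereocentres.

**Step 4**
Reactants: 7 (4R,5R)-5-(methoxycarbonyl)-2,2-dimethyl-1,3-dioxolane-4-carboxylic acid; 5 methyl (2Z,6Z)-8-acetoxy-2-bromo-6-methylocta-2,6-dienoate
Product: 8 methyl (4R,5S)-5-[(2E,6Z)-8-acetoxy-1-methoxy-6-methyl-1-oxoocta-2,6-dien-2-yl]-2,2-dimethyl-1,3-dioxolane-4-carboxylate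
Conditions: Ir[dF(CF3)ppy]2(dtbbpy)PF6 (1 mol%), NiCl2·glyme (10 mol%), dtbbpy (15 mol%), Cs2CO3 (1.5 equiv), DMSO, 450 nm LEDs, 25 °C (7: 1.5 equiv)
Reagents that add atoms: none
Why: Metallaphotoredox decarboxylative sp3–sp2 cross-coupling: the excited iridium photocatalyst oxidises the carboxylate to the dioxolan-4-yl radical, which is captured by the alkenyl–nickel species formed from 5 and coupled anti to the neighbouring CO2Me, giving the trans-dioxolane (9S set by the tartrate-derived C8) with retention of olefin geometry.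

**Step 5**
Reactants: 8 methyl (4R,5S)-5-[(2E,6Z)-8-acetoxy-1-methoxy-6-methyl-1-oxoocta-2,6-dien-2-yl]-2,2-dimethyl-1,3-dioxolane-4-carboxylate
Product: 10 methyl (2E,6Z)-8-hydroxy-2-[(4S,5S)-5-(hydroxymethyl)-2,2-dimethyl-1,3-dioxolan-4-yl]-6-methylocta-2,6-dienoate, via hydroxy acetate 9 (not isolated)
Conditions: NaBH4 (2.5 equiv), MeOH, 0 °C → rt; then K2CO3 (0.3 equiv), rt
Reagents that add atoms: none
Why: NaBH4 in methanol reduces only the α-alkoxy-activated ester and not the hindered conjugated C14 ester, and K2CO3-catalysed methanolysis then removes the allylic acetate in the same flask.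

**Step 6**
Reactants: 10 methyl (2E,6Z)-8-hydroxy-2-[(4S,5S)-5-(hydroxymethyl)-2,2-dimethyl-1,3-dioxolan-4-yl]-6-methylocta-2,6-dienoate
Product: 11 methyl (2E,6Z)-2-[(4S,5R)-5-formyl-2,2-dimethyl-1,3-dioxolan-4-yl]-6-methyl-8-oxoocta-2,6-dienoate
Conditions: Dess–Martin periodinane (2.6 equiv), NaHCO3, CH2Cl2, 0 °C → rt
Reagents that add atoms: none
Why: Buffered Dess–Martin oxidation converts both primary alcohols to aldehydes without epimerising the α-alkoxy aldehyde or isomerising the Z-enal.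

**Step 7**
Reactants: 11 methyl (2E,6Z)-2-[(4S,5R)-5-formyl-2,2-dimethyl-1,3-dioxolan-4-yl]-6-methyl-8-oxoocta-2,6-dienoate; 12 methyl acrylate
Product: 13 methyl (2E,6Z)-2-{(4S,5S)-5-[1-hydroxy-2-(methoxycarbonyl)prop-2-en-1-yl]-2,2-dimethyl-1,3-dioxolan-4-yl}-6-methyl-8-oxoocta-2,6-dienoate (mixture at the carbinol carbon)
Conditions: 12 (5 equiv), DABCO (0.5 equiv), 1,4-dioxane/H2O 1:1, rt, 36 h
Reagents that add atoms: none
Why: The Morita–Baylis–Hillman reaction occurs only at the electrophilic α-alkoxy aldehyde, the β,β-disubstituted enal being inert to the DABCO–acrylate zwitterion; the new carbinol centre is a mixture that is erased in step 8.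

**Step 8**
Reactants: 13 Baylis–Hillman alcohol
Product: 14 methyl (2E,6Z)-2-{(4S,5S)-5-[(1Z)-3-bromo-2-(methoxycarbonyl)prop-1-en-1-yl]-2,2-dimethyl-1,3-dioxolan-4-yl}-6-methyl-8-oxoocta-2,6-dienoate
Conditions: NBS (1.3 equiv), Me2S (1.5 equiv), CH2Cl2, 0 °C → rt
Reagents that add atoms: N-bromosuccinimide, BrN1C(=O)CCC1=O
Why: Corey–Kim-type activation of the alcohol as an alkoxysulfonium salt and SN2' attack of bromide gives the preferred (Z)-2-(bromomethyl)enoate with loss of the C7 carbinol centre.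

**Step 9**
Reactants: 14 allylic bromide enal
Product: 16 methyl (1(10)E,4Z,6R,7S,8S,9S)-8,9-(isopropylidenedioxy)-12-oxo-6,12-epoxygermacra-1(10),4,11(13)-trien-14-oate (the 6,12-olide), via seco hydroxy ester 15 (not isolated)
Conditions: CrCl2 (20 mol%), n-Bu4NBF4 (0.1 M), DMF, undivided cell, sacrificial Al anode, reticulated vitreous carbon cathode, constant current (2.5 F/mol), 14 added over 10 h (≤3 mM), 25 °C; then PPTS (cat.), PhH, 45 °C
Reagents that add atoms: none
Why: Proposed new method: the cathode regenerates divalent chromium from catalytic CrCl2, two equivalents of which turn the allylic bromide into a 2-(methoxycarbonyl)allyl trivalent chromium species that (after the usual E/Z equilibration) adds through its γ-carbon C7 to the tethered enal in a chair Zimmerman–Traxler transition state (anti addition, hence 6,7-trans), C6 approaching C7 anti to the C8–C9 bond while H8 eclipses the allyl plane to minimise A(1,3) strain, which sets 7S and 6R, and Al3+ from the anode takes over the alkoxide so that chromium turns over and the alkoxide lactonises onto the C12 ester; the closest known reactions are the stoichiometric CrCl2 Nozaki–Hiyama macrocyclisations of ω-formyl allylic bromides to germacranolides and the intermolecular electroreductive chromium-catalysed Nozaki–Hiyama–Kishi coupling, neither shown as a catalytic electrochemical ring closure of a 2-(bromomethyl)enoate.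

**Step 10**
Reactants: 16 acetonide lactone
Product: 17 methyl (1(10)E,4Z,6R,7R,8S,9S)-8,9-dihydroxy-12-oxo-6,12-epoxygermacra-1(10),4,11(13)-trien-14-oate
Conditions: TFA/H2O 9:1, 0 °C, 30 min
Reagents that add atoms: none
Why: Acid-catalysed acetal hydrolysis removes the isopropylidene group, while the lactone, the enoate and both olefin geometries are stable to cold aqueous TFA.

**Step 11**
Reactants: 17 8,9-diol
Product: 18 methyl (1(10)E,4Z,6R,7R,8S,9S)-9-acetoxy-8-hydroxy-12-oxo-6,12-epoxygermacra-1(10),4,11(13)-trien-14-oate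
Conditions: AcCl (1.05 equiv), 2,4,6-collidine, CH2Cl2, −78 → −40 °C
Reagents that add atoms: acetyl chloride, CC(Cl)=O
Why: Kinetically controlled acylation selects the allylic C9–OH, flanked by the planar C10, over the C8–OH, which is shielded by the ring-fusion carbon C7 and the lactone.

**Step 12**
Reactants: 18 9-acetate; 19 angelic acid ((2Z)-2-methylbut-2-enoic acid)
Product: 20 methyl (1(10)E,4Z,6R,7S,8S,9S)-9-acetoxy-8-[(2Z)-2-methylbut-2-enoyloxy]-12-oxo-6,12-epoxygermacra-1(10),4,11(13)-trien-14-oate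
Conditions: 19, 2,4,6-trichlorobenzoyl chloride, Et3N, PhMe, rt, 2 h; then 18, 75 °C
Reagents that add atoms: none
Why: Yamaguchi esterification through the mixed anhydride acylates the hindered C8–OH without DMAP and therefore without Z→E isomerisation of the angelate to the tiglate.

**Step 13**
Reactants: 20 15-deoxy diester
Product: 21 target, methyl (1(10)E,4E,6R,7S,8S,9S)-9-acetoxy-15-hydroxy-8-[(2Z)-2-methylbut-2-enoyloxy]-12-oxo-6,12-epoxygermacra-1(10),4,11(13)-trien-14-oate
Conditions: SeO2 (0.5 equiv), t-BuOOH (3 equiv), salicylic acid (10 mol%), CH2Cl2, 25 °C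
Reagents that add atoms: selenium dioxide, O=[Se]=O; tert-butyl hydroperoxide, CC(C)(C)OO
Why: Riley allylic oxidation (ene reaction, then [2,3]-sigmatropic shift) attacks the only non-conjugated alkene C4=C5, abstracts H from the C15 methyl and re-forms the double bond with CH2OH trans to C6, so the ring-cis geometry is kept, as in the SeO2 hydroxylation of vinylic methyls in germacranolides.

**Compound list**
1 | neryl acetate, (2Z)-3,7-dimethylocta-2,6-dien-1-yl acetate | CC(=O)OC/C=C(C)\CCC=C(C)C | starting material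
2 | secondary ozonide, (2Z)-5-(5,5-dimethyl-1,2,4-trioxolan-3-yl)-3-methylpent-2-en-1-yl acetate | CC(=O)OC/C=C(C)\CCC1OOC(C)(C)O1 | intermediate
3 | (4Z)-6-acetoxy-4-methylhex-4-enal | CC(=O)OC/C=C(C)\CCC=O | intermediate
4 | methyl (triphenylphosphoranylidene)acetate | COC(=O)C=P(c1ccccc1)(c1ccccc1)c1ccccc1 | starting material
5 | methyl (2Z,6Z)-8-acetoxy-2-bromo-6-methylocta-2,6-dienoate | COC(=O)/C(Br)=C/CC/C(C)=C\COC(C)=O | intermediate
6 | dimethyl (4R,5R)-2,2-dimethyl-1,3-dioxolane-4,5-dicarboxylate | COC(=O)[C@@H]1OC(C)(C)O[C@H]1C(=O)OC | starting material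
7 | (4R,5R)-5-(methoxycarbonyl)-2,2-dimethyl-1,3-dioxolane-4-carboxylic acid | OC(=O)[C@@H]1OC(C)(C)O[C@H]1C(=O)OC | intermediate
8 | methyl (4R,5S)-5-[(2E,6Z)-8-acetoxy-1-methoxy-6-methyl-1-oxoocta-2,6-dien-2-yl]-2,2-dimethyl-1,3-dioxolane-4-carboxylate | CC(=O)OC/C=C(C)\CC/C=C(/C(=O)OC)[C@@H]1OC(C)(C)O[C@H]1C(=O)OC | intermediate
9 | methyl (2E,6Z)-8-acetoxy-2-[(4S,5S)-5-(hydroxymethyl)-2,2-dimethyl-1,3-dioxolan-4-yl]-6-methylocta-2,6-dienoate | CC(=O)OC/C=C(C)\CC/C=C(/C(=O)OC)[C@@H]1OC(C)(C)O[C@H]1CO | intermediate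
10 | methyl (2E,6Z)-8-hydroxy-2-[(4S,5S)-5-(hydroxymethyl)-2,2-dimethyl-1,3-dioxolan-4-yl]-6-methylocta-2,6-dienoate | OC/C=C(C)\CC/C=C(/C(=O)OC)[C@@H]1OC(C)(C)O[C@H]1CO | intermediate
11 | methyl (2E,6Z)-2-[(4S,5R)-5-formyl-2,2-dimethyl-1,3-dioxolan-4-yl]-6-methyl-8-oxoocta-2,6-dienoate | O=C/C=C(C)\CC/C=C(/C(=O)OC)[C@@H]1OC(C)(C)O[C@H]1C=O | intermediate
12 | methyl acrylate | C=CC(=O)OC | starting material
13 | methyl (2E,6Z)-2-{(4S,5S)-5-[1-hydroxy-2-(methoxycarbonyl)prop-2-en-1-yl]-2,2-dimethyl-1,3-dioxolan-4-yl}-6-methyl-8-oxoocta-2,6-dienoate, carbinol epimers | O=C/C=C(C)\CC/C=C(/C(=O)OC)[C@@H]1OC(C)(C)O[C@H]1C(O)C(=C)C(=O)OC | intermediate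
14 | methyl (2E,6Z)-2-{(4S,5S)-5-[(1Z)-3-bromo-2-(methoxycarbonyl)prop-1-en-1-yl]-2,2-dimethyl-1,3-dioxolan-4-yl}-6-methyl-8-oxoocta-2,6-dienoate | O=C/C=C(C)\CC/C=C(/C(=O)OC)[C@@H]1OC(C)(C)O[C@H]1/C=C(\CBr)C(=O)OC | intermediate
15 | dimethyl (1(10)E,4Z,6R,7S,8S,9S)-6-hydroxy-8,9-(isopropylidenedioxy)germacra-1(10),4,11(13)-triene-12,14-dioate | O[C@@H]1/C=C(/C)CC/C=C(/C(=O)OC)[C@@H]2OC(C)(C)O[C@H]2[C@H]1C(=C)C(=O)OC | intermediate
16 | methyl (1(10)E,4Z,6R,7S,8S,9S)-8,9-(isopropylidenedioxy)-12-oxo-6,12-epoxygermacra-1(10),4,11(13)-trien-14-oate | C=C1C(=O)O[C@@H]2/C=C(/C)CC/C=C(/C(=O)OC)[C@@H]3OC(C)(C)O[C@H]3[C@@H]12 | intermediate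
17 | methyl (1(10)E,4Z,6R,7R,8S,9S)-8,9-dihydroxy-12-oxo-6,12-epoxygermacra-1(10),4,11(13)-trien-14-oate | C=C1C(=O)O[C@@H]2/C=C(/C)CC/C=C(/C(=O)OC)[C@H](O)[C@@H](O)[C@@H]12 | intermediate
18 | methyl (1(10)E,4Z,6R,7R,8S,9S)-9-acetoxy-8-hydroxy-12-oxo-6,12-epoxygermacra-1(10),4,11(13)-trien-14-oate | C=C1C(=O)O[C@@H]2/C=C(/C)CC/C=C(/C(=O)OC)[C@H](OC(C)=O)[C@@H](O)[C@@H]12 | intermediate
19 | angelic acid, (2Z)-2-methylbut-2-enoic acid | C/C=C(/C)C(=O)O | starting material
20 | methyl (1(10)E,4Z,6R,7S,8S,9S)-9-acetoxy-8-[(2Z)-2-methylbut-2-enoyloxy]-12-oxo-6,12-epoxygermacra-1(10),4,11(13)-trien-14-oate | C=C1C(=O)O[C@@H]2/C=C(/C)CC/C=C(/C(=O)OC)[C@H](OC(C)=O)[C@@H](OC(=O)/C(C)=C\C)[C@@H]12 | intermediate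
21 | methyl (1(10)E,4E,6R,7S,8S,9S)-9-acetoxy-15-hydroxy-8-[(2Z)-2-methylbut-2-enoyloxy]-12-oxo-6,12-epoxygermacra-1(10),4,11(13)-trien-14-oate (CNP0216801.4) | C=C1C(=O)O[C@@H]2/C=C(/CO)CC/C=C(/C(=O)OC)[C@H](OC(C)=O)[C@@H](OC(=O)/C(C)=C\C)[C@@H]12 | target

**Count**
Total steps: 13. Longest linear sequence: 12 (steps 1, 2, 4–13 from neryl acetate).

**Steps most likely to fail**

Step 9 (the proposed new step; ring closure, C6/C7 stereocentres). The catalytic electrochemical turnover and the facial selectivity in the macrocyclic transition state are both unproven. Fallback, known chemistry, sets out from 14 and comes back at 16: the electrode-driven catalytic cascade is given up for the classical stoichiometric organochromium route in two isolated operations. Bromide 14 is added by syringe pump (final 2 mM) to CrCl2 (8 equiv) in DMF/THF at 25 °C, the stoichiometric Nozaki–Hiyama macrocyclisation used for ten-membered germacranolide rings. The seco hydroxy ester 15 is isolated after aqueous work-up and lactonised separately with p-TsOH (cat.) in benzene to 16. No compound outside the list is made (F0).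

Step 11 (regioselective mono-acetylation). The two secondary hydroxyls may not be discriminated well by a small acylating agent. Fallback sets out from 17 and comes back at 20, bypassing 18: the hydroxyls are told apart by a bulky silyl chloride and the order of acylation is reversed. TESCl (1.05 equiv), imidazole, DMF, −40 °C gives the 9-O-triethylsilyl ether F1. Yamaguchi angeloylation as in step 12 gives the 8-angelate 9-silyl ether F2. HF·pyridine in THF at 0 °C gives the 8-angelate 9-alcohol F3, and Ac2O, DMAP, pyridine then gives 20.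

Step 13 (late C15 hydroxylation). The C4=C5 olefin is deactivated by the allylic lactone oxygen, and forcing conditions endanger the angelate. Fallback sets out from 16 and comes back at 21: the oxidation is moved to the robust acetonide stage and the new hydroxyl is carried protected. SeO2 (1.2 equiv) in 1,4-dioxane at 70 °C gives the 15-hydroxy acetonide lactone F4. TBDPSCl, imidazole, DMF gives the 15-silyl ether F5. 80% aqueous AcOH at 40 °C gives the 15-silyloxy 8,9-diol F6. The conditions of steps 11 and 12 give the 15-silyloxy 9-acetate F7 and then the 15-silyloxy 9-acetate 8-angelate F8. HF·pyridine in THF removes the silyl group to give 21.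

**Further compounds**
F0 | step 9 | none | none
F1 | step 11 | methyl (1(10)E,4Z,6R,7R,8S,9S)-8-hydroxy-9-(triethylsilyloxy)-12-oxo-6,12-epoxygermacra-1(10),4,11(13)-trien-14-oate | C=C1C(=O)O[C@@H]2/C=C(/C)CC/C=C(/C(=O)OC)[C@H](O[Si](CC)(CC)CC)[C@@H](O)[C@@H]12
F2 | step 11 | methyl (1(10)E,4Z,6R,7S,8S,9S)-8-[(2Z)-2-methylbut-2-enoyloxy]-9-(triethylsilyloxy)-12-oxo-6,12-epoxygermacra-1(10),4,11(13)-trien-14-oate | C=C1C(=O)O[C@@H]2/C=C(/C)CC/C=C(/C(=O)OC)[C@H](O[Si](CC)(CC)CC)[C@@H](OC(=O)/C(C)=C\C)[C@@H]12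
F3 | step 11 | methyl (1(10)E,4Z,6R,7S,8S,9S)-9-hydroxy-8-[(2Z)-2-methylbut-2-enoyloxy]-12-oxo-6,12-epoxygermacra-1(10),4,11(13)-trien-14-oate | C=C1C(=O)O[C@@H]2/C=C(/C)CC/C=C(/C(=O)OC)[C@H](O)[C@@H](OC(=O)/C(C)=C\C)[C@@H]12
F4 | step 13 | methyl (1(10)E,4E,6R,7S,8S,9S)-15-hydroxy-8,9-(isopropylidenedioxy)-12-oxo-6,12-epoxygermacra-1(10),4,11(13)-trien-14-oate | C=C1C(=O)O[C@@H]2/C=C(/CO)CC/C=C(/C(=O)OC)[C@@H]3OC(C)(C)O[C@H]3[C@@H]12
F5 | step 13 | methyl (1(10)E,4E,6R,7S,8S,9S)-15-(tert-butyldiphenylsilyloxy)-8,9-(isopropylidenedioxy)-12-oxo-6,12-epoxygermacra-1(10),4,11(13)-trien-14-oate | C=C1C(=O)O[C@@H]2/C=C(/CO[Si](c3ccccc3)(c4ccccc4)C(C)(C)C)CC/C=C(/C(=O)OC)[C@@H]5OC(C)(C)O[C@H]5[C@@H]12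
F6 | step 13 | methyl (1(10)E,4E,6R,7R,8S,9S)-15-(tert-butyldiphenylsilyloxy)-8,9-dihydroxy-12-oxo-6,12-epoxygermacra-1(10),4,11(13)-trien-14-oate | C=C1C(=O)O[C@@H]2/C=C(/CO[Si](c3ccccc3)(c4ccccc4)C(C)(C)C)CC/C=C(/C(=O)OC)[C@H](O)[C@@H](O)[C@@H]12
F7 | step 13 | methyl (1(10)E,4E,6R,7R,8S,9S)-9-acetoxy-15-(tert-butyldiphenylsilyloxy)-8-hydroxy-12-oxo-6,12-epoxygermacra-1(10),4,11(13)-trien-14-oate | C=C1C(=O)O[C@@H]2/C=C(/CO[Si](c3ccccc3)(c4ccccc4)C(C)(C)C)CC/C=C(/C(=O)OC)[C@H](OC(C)=O)[C@@H](O)[C@@H]12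
F8 | step 13 | methyl (1(10)E,4E,6R,7S,8S,9S)-9-acetoxy-15-(tert-butyldiphenylsilyloxy)-8-[(2Z)-2-methylbut-2-enoyloxy]-12-oxo-6,12-epoxygermacra-1(10),4,11(13)-trien-14-oate | C=C1C(=O)O[C@@H]2/C=C(/CO[Si](c3ccccc3)(c4ccccc4)C(C)(C)C)CC/C=C(/C(=O)OC)[C@H](OC(C)=O)[C@@H](OC(=O)/C(C)=C\C)[C@@H]12
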